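**Retrosynthetic overview**
1. The diaryl ether C–O bond is made last. The target comes from the o-quinone diazide of ring A (2,3,4-tribromo-6-diazocyclohexa-2,4-dien-1-one) and 2,4-dibromophenol (ring B) by a new Rh-carbenoid O–H insertion. The N2-bearing carbon becomes C–OAr and the carbonyl O becomes the free OH.
2. The diazo oxide comes from 6-amino-2,3,4-tribromophenol by diazotisation, and that amine from 2,3,4-tribromo-6-nitrophenol by nitro reduction.
3. The nitrophenol comes from 5-bromo-2-nitrophenol and 2 Br2. OH, NO2 and Br all direct to the same two carbons.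
4. No ring is built, since both benzene rings are bought. Ring A is fully substituted first and ring B is attached in the last step.

Assumption: the SMILES holds no stereocentre and the diaryl ether axis rotates freely. The target is therefore achiral, "single enantiomer" does not apply, and no stereocontrol step is needed.

**Step 1**
Reactants: 1 5-bromo-2-nitrophenol
Product: 3 2,3,4-tribromo-6-nitrophenol, via 4,5-dibromo-2-nitrophenol 2 (not isolated)
Conditions: Br2 (2.6 equiv), AcOH, rt 2 h then 85 °C 4 h; air purge, H2O, filter
Reagents that add atoms: bromine, BrBr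
Why: Electrophilic aromatic bromination in which OH (ortho/para), NO2 (meta) and the C5–Br (ortho) all point to C4 and C6, while C3 (ortho to NO2, meta to OH) stays inert, so the para position reacts first (2) and then the remaining ortho position; no stereocentre is formed.

**Step 2**
Reactants: 3 2,3,4-tribromo-6-nitrophenol
Product: 4 6-amino-2,3,4-tribromophenol
Conditions: Na2S2O4 (4 equiv), EtOH/H2O 1:1, 70 °C, N2, 1 h
Reagents that add atoms: none
Why: Dithionite nitro reduction proceeds by electron transfer to the nitro group only and leaves aryl bromides untouched, and the product is used promptly because aminophenols oxidise in air.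

**Step 3**
Reactants: 4 6-amino-2,3,4-tribromophenol
Product: 5 2,3,4-tribromo-6-diazocyclohexa-2,4-dien-1-one (= 2,3,4-tribromo-6-diazoniophenolate)
Conditions: t-BuONO (1.3 equiv), AcOH/MeCN 1:4, 0 °C to rt, dark, 2 h; ice-water, filter
Reagents that add atoms: tert-butyl nitrite, CC(C)(C)ON=O
Why: Diazotisation of an o-aminophenol gives a 2-hydroxyarenediazonium ion that is a far stronger acid than AcOH, so it loses its OH proton at once and the neutral diazo oxide precipitates on dilution, while the halide-free medium rules out SNAr exchange of the bromine para to N2+.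

**Step 4**
Reactants: 5 2,3,4-tribromo-6-diazocyclohexa-2,4-dien-1-one; 6 2,4-dibromophenol
Product: 8 2,3,4-tribromo-6-(2,4-dibromophenoxy)phenol, via oxonium phenolate ylide 7 (not isolated)
Conditions: Rh2(esp)2 (2 mol %), 6 (3 equiv), 4 Å MS, DCE, 80 °C, dark, 5 added over 4 h by syringe pump
Reagents that add atoms: none
Why: Proposed new method: Rh(II)-catalysed O–H insertion of a phenol into a monocyclic polyhalogenated o-benzoquinone diazide, giving a 2-aryloxyphenol directly; the diazo carbon of 5 attacks the axial site of Rh2(esp)2 and loses N2 to give a rhodium quinoid carbene whose carbene carbon is strongly electrophilic because nucleophile addition restores aromaticity, the oxygen of 6 adds there (its para and one ortho carbon are blocked by Br and its ring is deactivated, so C-attack and azo coupling are slow), Rh leaves to give ylide 7, and an irreversible 1,4-proton shift from the oxonium to the neighbouring phenolate gives 8, so the carbon that bore nitrogen carries OAr and the old phenol oxygen stays as free OH without any protecting group; metal catalysis in the dark at 80 °C (expected to be below the uncatalysed decomposition of such diazo oxides) holds back the Wolff ring contraction, slow addition and excess 6 hold back carbene dimerisation, and the OH of 8, flanked by Br and OAr, does not compete; the closest known reaction types are Rh(II)-catalysed O–H insertion of α-diazocarbonyl compounds into phenols and of 1,2-diazonaphthoquinones into alcohols; no stereocentre is formed.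

**Compound list**
1 | 5-bromo-2-nitrophenol | Oc1cc(Br)ccc1[N+](=O)[O-] | starting material
2 | 4,5-dibromo-2-nitrophenol | Oc1cc(Br)c(Br)cc1[N+](=O)[O-] | intermediate (not isolated)
3 | 2,3,4-tribromo-6-nitrophenol | Oc1c(Br)c(Br)c(Br)cc1[N+](=O)[O-] | intermediate
4 | 6-amino-2,3,4-tribromophenol | Nc1cc(Br)c(Br)c(Br)c1O | intermediate
5 | 2,3,4-tribromo-6-diazocyclohexa-2,4-dien-1-one | O=C1C(Br)=C(Br)C(Br)=CC1=[N+]=[N-] | intermediate
6 | 2,4-dibromophenol | Oc1ccc(Br)cc1Br | starting material
7 | oxonium phenolate ylide, 2,3,4-tribromo-6-[(2,4-dibromophenyl)oxonio]phenolate | [O-]c1c(Br)c(Br)c(Br)cc1[OH+]c1ccc(Br)cc1Br | intermediate (not isolated)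
8 | 2,3,4-tribromo-6-(2,4-dibromophenoxy)phenol | Oc1c(Oc2ccc(Br)cc2Br)cc(Br)c(Br)c1Br | target

**Totals**
Total step count: 4. Longest linear sequence: 4 (1 → 3 → 4 → 5 → 8); 6 enters in the last step.

**Three steps most likely to fail**

Step 4 (the new step).
- Risks: N2 loss from the electron-poor diazo oxide on Rh may be too slow. Wolff ring contraction may occur, with the ketene trapped by 6 as an aryl ester. The carbene may dimerise to a toxic hexabromodibenzo-p-dioxin.
- Fallback: it uses known chemistry only, sets out from 6 and comes back at 8. Compound 6 is joined to commercial 5-bromo-2-fluorobenzaldehyde (O=Cc1cc(Br)ccc1F) by SNAr (K2CO3, DMAc, 130 °C) to give 5-bromo-2-(2,4-dibromophenoxy)benzaldehyde F1. Baeyer–Villiger oxidation (mCPBA, CH2Cl2, 40 °C) gives 5-bromo-2-(2,4-dibromophenoxy)phenyl formate F2. Base-catalysed methanolysis (cat. K2CO3, MeOH, rt) gives 5-bromo-2-(2,4-dibromophenoxy)phenol F3. The free OH of F3 then directs Br2 (2.1 equiv, AcOH, rt) to its para position and its one free ortho position, next to the bromine already present, which gives 8.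

Step 3.
- Risks: the weakly basic, hindered amine 4 may be nitrosated slowly or be oxidised. The tribromo diazo oxide may lose its para bromine or decompose on isolation. It is an energetic solid and must be kept cold, dark and on a small scale.
- Fallback: it reverses the order of bromination and diazotisation, sets out from 1 and comes back at 5. Compound 1 is reduced (Na2S2O4, EtOH/H2O) to the more basic 2-amino-5-bromophenol F4. This is diazotised (t-BuONO, AcOH/MeCN, 0 °C) to 3-bromo-6-diazocyclohexa-2,4-dien-1-one F5. Ring bromination of F5 (Br2, 2.1 equiv, aqueous AcOH, 0–20 °C, dark) gives 5, because the phenolate oxygen (ortho/para) and the diazonium group (meta) direct to the same two carbons.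

Step 1.
- Risks: the second bromination at the crowded carbon between OH and Br may stall at 2, and forcing conditions may cause ipso bromodenitration.
- Fallback: it brominates a more electron-rich ring, sets out from 1 and comes back at 4, skipping steps 1 and 2. Compound 1 is reduced to 2-amino-5-bromophenol F4 as above. N-acylation (trifluoroacetic anhydride, pyridine, CH2Cl2, 0 °C) gives N-(4-bromo-2-hydroxyphenyl)-2,2,2-trifluoroacetamide F6, in which the nitrogen is switched off as a director. Br2 (2.1 equiv, AcOH, rt) under OH control gives 2,2,2-trifluoro-N-(3,4,5-tribromo-2-hydroxyphenyl)acetamide F7. Cleavage of the amide (K2CO3, MeOH/H2O, 50 °C) gives 4.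

**Further compounds**
F1 | step 4 | 5-bromo-2-(2,4-dibromophenoxy)benzaldehyde | O=Cc1cc(Br)ccc1Oc1ccc(Br)cc1Br
F2 | step 4 | 5-bromo-2-(2,4-dibromophenoxy)phenyl formate | O=COc1cc(Br)ccc1Oc1ccc(Br)cc1Br
F3 | step 4 | 5-bromo-2-(2,4-dibromophenoxy)phenol | Oc1cc(Br)ccc1Oc1ccc(Br)cc1Br
F4 | step 3 | 2-amino-5-bromophenol | Nc1ccc(Br)cc1O
F5 | step 3 | 3-bromo-6-diazocyclohexa-2,4-dien-1-one | O=C1C=C(Br)C=CC1=[N+]=[N-]
F6 | step 1 | N-(4-bromo-2-hydroxyphenyl)-2,2,2-trifluoroacetamide | O=C(Nc1ccc(Br)cc1O)C(F)(F)F
F7 | step 1 | 2,2,2-trifluoro-N-(3,4,5-tribromo-2-hydroxyphenyl)acetamide | O=C(Nc1cc(Br)c(Br)c(Br)c1O)C(F)(F)F
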